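**Strategy.** Ring A of the chroman (C4a, C5–C8, C8a) is an unsymmetrical phloroglucinol: OH at C5 and C7, formyl only at C6, hydrogen at C8, ether O1 on C8a. Everything rests on disconnecting C5–C6 and tracing ring A back to a fused 2-pyranone in which C5 is the lactone carbonyl, C7 the oxygen-bearing ring carbon and C6 a side-chain methylene carrying the masked formyl group. Methoxide then opens the lactone and Claisen recyclization closes ring A as the arene in one operation, with no electrophilic substitution. The precursor is a 3,4-dihydro-2H-pyrano[4,3-b]pyran-5-one carrying all three stereocentres, a MOM-protected ring B and a 7-(1,3-dioxolan-2-ylmethyl) chain.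

Key step: step 5

**Remarks on the chemistry (one line each)**
- Structure check: the target is (2R,3R,4S), with the aryl group trans to isopropyl and isopropyl cis to isobutyl; atom labels O1, C2–C4, C4a, C5, C7, C8, C8a are the same in the pyranopyranones and in the chroman (position 6 is the ring oxygen before the key step and the new carbon after it).
- Ring B phenols are capped as MOM ethers before the base step, because free ortho/para phenoxides would expel O1 through an ortho-quinone methide and undo the O1/C5-OH differentiation on which the strategy relies.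
- The masked formyl group is carried as the ethylene acetal, which should tolerate the two anhydrous acid steps better than a dimethyl acetal; the side chain is installed by C-formylation of the lactone dianion followed by acetalization.
- The pseudoenantiomer of the primary amine (quinine- or quinidine-derived) is chosen so that it directs the pyranone to the Si face of the enal β-carbon (giving 4S).
- Assumption: 2,4-diformylphloroglucinol is taken as purchasable.

**Route**

Step 1
Reactants: 1 triacetic acid lactone (4-hydroxy-6-methyl-2H-pyran-2-one); 2 ethyl formate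
Product: 4 6-(1,3-dioxolan-2-ylmethyl)-4-hydroxy-2H-pyran-2-one, via formylmethyl pyranone 3 (not isolated)
Conditions: LiN(iPr)2 (2.2 equiv), THF, −78 °C; 2, −78 → 0 °C; HCl (dioxane) to pH 3; then HOCH2CH2OH, TsOH·H2O (cat.), toluene, reflux, azeotropic removal of water
Reagents that add atoms: ethylene glycol, OCCO
Why: The dianion carries its second charge on the 6-methyl carbon, which is C-acylated by the formate (Claisen-type acylation), and the enolised aldehyde is trapped at once as the dioxolane by acid-catalysed acetalization, the way formylacetone salts are converted into their acetals.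

Step 2
Reactants: 4 6-(1,3-dioxolan-2-ylmethyl)-4-hydroxy-2H-pyran-2-one; 5 (E)-2-isopropyl-5-methylhex-2-enal
Product: 7 (4S)-7-(1,3-dioxolan-2-ylmethyl)-4-isobutyl-3-isopropyl-4H-pyrano[4,3-b]pyran-5-one, via lactol 6 (not isolated)
Conditions: 9-amino-9-deoxy-epi-quinine or 9-amino-9-deoxy-epi-quinidine (20 mol %, the pseudoenantiomer that leads to the 4S series), CF3CO2H (40 mol %), CHCl3, 40 °C; then TsOH·H2O (0.6 equiv), toluene, 100 °C, azeotropic removal of water
Reagents that add atoms: none
Why: Iminium-ion activation of the α-branched enal by the primary amine should let C3 of the acidic pyranone add to the Si face of the β-carbon (organocatalytic Michael addition–lactolization), setting C4 as S under catalyst control, and acid-catalysed dehydration then erases the uncontrolled C2 and C3 centres of the lactol to leave a single enol ether.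

Step 3
Reactants: 7 (4S)-7-(1,3-dioxolan-2-ylmethyl)-4-isobutyl-3-isopropyl-4H-pyrano[4,3-b]pyran-5-one; 8 2,4-diformylphloroglucinol
Product: 9 (2R,3R,4S)-2-(3,5-diformyl-2,4,6-trihydroxyphenyl)-7-(1,3-dioxolan-2-ylmethyl)-4-isobutyl-3-isopropyl-3,4-dihydro-2H-pyrano[4,3-b]pyran-5-one
Conditions: 8 (1.5 equiv), TsOH (anhydrous, 30 mol %), MeCN, 4 Å molecular sieves, 50 °C
Reagents that add atoms: none
Why: In this Brønsted-acid hydroarylation of an enol ether (Friedel–Crafts alkylation by a cyclic oxocarbenium ion, C-glycosylation type) the proton should add to C3 opposite the C4 isobutyl group, which allylic strain with the C5 carbonyl holds pseudoaxial, so that isopropyl ends up cis to isobutyl (3R), and the arene then attacks C2 anti to both alkyl groups (2R), the same equatorial, 2,3-trans aryl placement that reversible ionisation of the benzylic C2–O1 bond would favour.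

Step 4
Reactants: 9 (2R,3R,4S)-2-(3,5-diformyl-2,4,6-trihydroxyphenyl)-7-(1,3-dioxolan-2-ylmethyl)-4-isobutyl-3-isopropyl-3,4-dihydro-2H-pyrano[4,3-b]pyran-5-one
Product: 10 (2R,3R,4S)-2-[3,5-diformyl-2,4,6-tris(methoxymethoxy)phenyl]-7-(1,3-dioxolan-2-ylmethyl)-4-isobutyl-3-isopropyl-3,4-dihydro-2H-pyrano[4,3-b]pyran-5-one
Conditions: MOMCl (6 equiv), iPr2NEt (8 equiv), CH2Cl2, 0 °C → rt
Reagents that add atoms: chloromethyl methyl ether (MOMCl), COCCl
Why: Williamson-type O-alkylation of the three acidic phenols removes every ortho and para phenoxide of ring B, so the following base step cannot ionise the C2–O1 bond through an ortho-quinone methide, and it uses groups that leave together with the acetal in acid.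

Step 5
Reactants: 10 (2R,3R,4S)-2-[3,5-diformyl-2,4,6-tris(methoxymethoxy)phenyl]-7-(1,3-dioxolan-2-ylmethyl)-4-isobutyl-3-isopropyl-3,4-dihydro-2H-pyrano[4,3-b]pyran-5-one
Product: 12 5-[(2R,3R,4S)-6-(1,3-dioxolan-2-yl)-5,7-dihydroxy-4-isobutyl-3-isopropylchroman-2-yl]-2,4,6-tris(methoxymethoxy)benzene-1,3-dicarbaldehyde, via keto ester 11 (not isolated)
Conditions: NaOMe (8 equiv), MeOH (0.02 M), 60 °C; AcOH (8 equiv), 0 °C; crude product carried on
Reagents that add atoms: none
Why: Methoxide adds to the lactone carbonyl C5 and the ring opens to keto ester 11 (methyl ester on C4a, ketone at C7), whose C6 enolate, reached by proton exchange or by reversible β-elimination and re-addition at the acetal, attacks the ester carbonyl, after which methoxide leaves and the 5-alkoxycyclohexene-1,3-dione tautomerises to the benzene ring. The closest known reaction types are the base-induced recyclization of 4-oxy-6-alkyl-2-pyranones to resorcinol and phloroglucinol derivatives and the NaOMe-mediated Claisen (Dieckmann-type) cyclization of δ-keto esters to cyclohexane-1,3-diones. Ring A closes by a 6-(enolendo)-exo-trig attack of C6 on the ester carbon C5. No stereocentre is formed, and C2, C3 and C4 carry no acidic hydrogen, so they should pass unchanged. The step needs C6 and not C8 to act as the nucleophile and the C2–O1 bond to stay intact: only C6 can reach C5 through a six-membered transition state (C8 would close a four-membered ring), the C4a=C8a enol ether holds the ester and the ketone chain cis, and the MOM ethers of ring B shut off quinone-methide ionisation. The methoxide that is borrowed is returned, so the step is an isomerisation in which O1 on C8a, the acetal carbon on C6 and the hydrogen on C8 are fixed by connectivity.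

Step 6
Reactants: 12 5-[(2R,3R,4S)-6-(1,3-dioxolan-2-yl)-5,7-dihydroxy-4-isobutyl-3-isopropylchroman-2-yl]-2,4,6-tris(methoxymethoxy)benzene-1,3-dicarbaldehyde
Product: 13 5-[(2R,3R,4S)-6-formyl-5,7-dihydroxy-4-isobutyl-3-isopropylchroman-2-yl]-2,4,6-trihydroxybenzene-1,3-dicarbaldehyde (target, CNP0328914.1)
Conditions: HCl (2 M aq.), MeOH/THF, 40 °C
Reagents that add atoms: water, O
Why: Acid-catalysed acetal hydrolysis and methanolysis of the aryl MOM ethers (acetal exchange), both eased by the neighbouring hydroxyl or carbonyl groups, should release the C6 formyl group and the three ring B phenols in one operation, with methanol trapping the methoxymethyl cation as dimethoxymethane so that C8 of ring A is not alkylated.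

**Compound list**

1 | triacetic acid lactone (4-hydroxy-6-methyl-2H-pyran-2-one) | CC1=CC(O)=CC(=O)O1 | starting material
2 | ethyl formate | CCOC=O | starting material
3 | 4-hydroxy-6-(2-oxoethyl)-2H-pyran-2-one (aldehyde/enol tautomers) | O=CCC1=CC(O)=CC(=O)O1 | intermediate (not isolated)
4 | 6-(1,3-dioxolan-2-ylmethyl)-4-hydroxy-2H-pyran-2-one | OC1=CC(=O)OC(CC2OCCO2)=C1 | intermediate
5 | (E)-2-isopropyl-5-methylhex-2-enal | CC(C)C/C=C(/C=O)C(C)C | starting material
6 | (4S)-7-(1,3-dioxolan-2-ylmethyl)-2-hydroxy-4-isobutyl-3-isopropyl-3,4-dihydro-2H-pyrano[4,3-b]pyran-5-one (mixture at C2 and C3) | CC(C)C[C@@H]1C2=C(C=C(CC3OCCO3)OC2=O)OC(O)C1C(C)C | intermediate (not isolated)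
7 | (4S)-7-(1,3-dioxolan-2-ylmethyl)-4-isobutyl-3-isopropyl-4H-pyrano[4,3-b]pyran-5-one | CC(C)C[C@@H]1C2=C(C=C(CC3OCCO3)OC2=O)OC=C1C(C)C | intermediate
8 | 2,4-diformylphloroglucinol (2,4,6-trihydroxybenzene-1,3-dicarbaldehyde) | O=Cc1c(O)cc(O)c(C=O)c1O | starting material
9 | (2R,3R,4S)-2-(3,5-diformyl-2,4,6-trihydroxyphenyl)-7-(1,3-dioxolan-2-ylmethyl)-4-isobutyl-3-isopropyl-3,4-dihydro-2H-pyrano[4,3-b]pyran-5-one | CC(C)C[C@@H]1C2=C(C=C(CC3OCCO3)OC2=O)O[C@@H](c2c(O)c(C=O)c(O)c(C=O)c2O)[C@@H]1C(C)C | intermediate
10 | (2R,3R,4S)-2-[3,5-diformyl-2,4,6-tris(methoxymethoxy)phenyl]-7-(1,3-dioxolan-2-ylmethyl)-4-isobutyl-3-isopropyl-3,4-dihydro-2H-pyrano[4,3-b]pyran-5-one (precursor of the key step) | CC(C)C[C@@H]1C2=C(C=C(CC3OCCO3)OC2=O)O[C@@H](c2c(OCOC)c(C=O)c(OCOC)c(C=O)c2OCOC)[C@@H]1C(C)C | intermediate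
11 | methyl (2R,3R,4S)-2-[3,5-diformyl-2,4,6-tris(methoxymethoxy)phenyl]-6-[3-(1,3-dioxolan-2-yl)-2-oxopropyl]-4-isobutyl-3-isopropyl-3,4-dihydro-2H-pyran-5-carboxylate (as its sodium enolate) | CC(C)C[C@@H]1C(C(=O)OC)=C(CC(=O)CC2OCCO2)O[C@@H](c2c(OCOC)c(C=O)c(OCOC)c(C=O)c2OCOC)[C@@H]1C(C)C | intermediate (not isolated)
12 | 5-[(2R,3R,4S)-6-(1,3-dioxolan-2-yl)-5,7-dihydroxy-4-isobutyl-3-isopropylchroman-2-yl]-2,4,6-tris(methoxymethoxy)benzene-1,3-dicarbaldehyde (product of the key step) | CC(C)C[C@@H]1c2c(cc(O)c(C3OCCO3)c2O)O[C@@H](c2c(OCOC)c(C=O)c(OCOC)c(C=O)c2OCOC)[C@@H]1C(C)C | intermediate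
13 | 5-[(2R,3R,4S)-6-formyl-5,7-dihydroxy-4-isobutyl-3-isopropylchroman-2-yl]-2,4,6-trihydroxybenzene-1,3-dicarbaldehyde | CC(C)C[C@@H]1c2c(cc(O)c(C=O)c2O)O[C@@H](c2c(O)c(C=O)c(O)c(C=O)c2O)[C@@H]1C(C)C | target

**Step count and risk**

Total steps: 6. Longest linear sequence: 6 (1 → 4 → 7 → 9 → 10 → 12 → 13).

Steps most likely to fail:

1. Step 5 (key step). After lactone opening, enolisation may occur mainly at the more acidic C8, so that retro-Claisen cleavage of the C7–C8 bond or aldol attack of enolates on the ring B formyl groups outruns C5–C6 bond formation. The fallback sets out from 10 and comes back at 13. The ethylene acetal of 10 alone is hydrolysed (pyridinium p-toluenesulfonate, wet acetone, 50 °C, conditions that aryl MOM ethers should survive) to the enolised (2R,3R,4S)-2-[3,5-diformyl-2,4,6-tris(methoxymethoxy)phenyl]-4-isobutyl-3-isopropyl-7-(2-oxoethyl)-3,4-dihydro-2H-pyrano[4,3-b]pyran-5-one F1. Mg(OMe)2 in MeOH at reflux then opens the lactone to a β-keto aldehyde in which C6 is the only doubly stabilised enolate position. Its chelated enolate acylates on the ester, as in the classical Claisen cyclization of 3,5,7-tricarbonyl esters to 2-acylphloroglucinols, and should give 5-[(2R,3R,4S)-6-formyl-5,7-dihydroxy-4-isobutyl-3-isopropylchroman-2-yl]-2,4,6-tris(methoxymethoxy)benzene-1,3-dicarbaldehyde F2 directly. HCl in MeOH/THF removes the three MOM groups and gives 13.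

2. Step 3. C-arylation by the arene, which two formyl groups deactivate, may be slower than loss of the C3 proton from the oxocarbenium ion, so that the ion shuttles back to 7, facial control at C3 erodes and the acetal suffers. The fallback sets out from 7 and comes back at 9. Phloroglucinol (Oc1cc(O)cc(O)c1, 5 equiv), a far stronger π-nucleophile, is used under the same acid catalysis at 0 °C to capture the first-formed cis oxocarbenium ion, giving (2R,3R,4S)-7-(1,3-dioxolan-2-ylmethyl)-4-isobutyl-3-isopropyl-2-(2,4,6-trihydroxyphenyl)-3,4-dihydro-2H-pyrano[4,3-b]pyran-5-one F3. Twofold Vilsmeier–Haack formylation (POCl3, DMF, MeCN, 0 °C → rt; aqueous NaOAc) of the only electron-rich arene then installs both formyl groups of ring B and gives 9.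

3. Step 2. Iminium formation from the α-branched enal may be slow, so that an uncatalysed background addition or 1,2-addition (Knoevenagel condensation, then oxa-6π closure to a 2H-pyran) lowers enantiopurity and conversion. The fallback sets out from 4 and comes back at lactol 6, which is dehydrated to 7 as in step 2. Both alkyl groups are brought in from isovaleraldehyde (CC(C)CC=O, two molecules). Amine-catalysed Knoevenagel condensation with 4 gives the electron-poor oxadiene 6-(1,3-dioxolan-2-ylmethyl)-3-(3-methylbutylidene)-2H-pyran-2,4(3H)-dione F4 in the flask. This is trapped in an inverse-electron-demand hetero-Diels–Alder reaction by the enamine that a second molecule of isovaleraldehyde forms with a diphenylprolinol trimethylsilyl ether (the enantiomer that leads to 4S). Hydrolysis of the aminal gives 6 with C4 set under catalyst control; its C3 configuration does not matter because the dehydration erases it.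

**Further compounds**

F1 | step 5 | (2R,3R,4S)-2-[3,5-diformyl-2,4,6-tris(methoxymethoxy)phenyl]-4-isobutyl-3-isopropyl-7-(2-oxoethyl)-3,4-dihydro-2H-pyrano[4,3-b]pyran-5-one | CC(C)C[C@@H]1C2=C(C=C(CC=O)OC2=O)O[C@@H](c2c(OCOC)c(C=O)c(OCOC)c(C=O)c2OCOC)[C@@H]1C(C)C
F2 | step 5 | 5-[(2R,3R,4S)-6-formyl-5,7-dihydroxy-4-isobutyl-3-isopropylchroman-2-yl]-2,4,6-tris(methoxymethoxy)benzene-1,3-dicarbaldehyde | CC(C)C[C@@H]1c2c(cc(O)c(C=O)c2O)O[C@@H](c2c(OCOC)c(C=O)c(OCOC)c(C=O)c2OCOC)[C@@H]1C(C)C
F3 | step 3 | (2R,3R,4S)-7-(1,3-dioxolan-2-ylmethyl)-4-isobutyl-3-isopropyl-2-(2,4,6-trihydroxyphenyl)-3,4-dihydro-2H-pyrano[4,3-b]pyran-5-one | CC(C)C[C@@H]1C2=C(C=C(CC3OCCO3)OC2=O)O[C@@H](c2c(O)cc(O)cc2O)[C@@H]1C(C)C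
F4 | step 2 | 6-(1,3-dioxolan-2-ylmethyl)-3-(3-methylbutylidene)-2H-pyran-2,4(3H)-dione | CC(C)CC=C1C(=O)C=C(CC2OCCO2)OC1=O
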